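**Plan**
1. Retrosynthetic cuts, in order: O1–C8a of the naringenin part (unit 2) by intramolecular SNAr on a C8a–F carbon; C4–C4a of unit 2 (aryllithium + Weinreb amide); in the eriodictyol part (unit 1) O1–C8a (SNAr) and C2–C3 (aldol); last the inter-unit bond C3(unit 1)–C8(unit 2), made as a CH2–aryl bond by Pd ketone α-arylation.
2. Forward: one fluoroarene (2) gives ketone 5 and the mirror-symmetric dibromide 6; these give deoxybenzoin 7, then the pyranone ring of unit 1 (11), which is masked as a 4-silyloxyflavan (13); the acyl chain of unit 2 is attached (19), its pyranone ring is closed (21), then reoxidation and debenzylation.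
3. Enabling feature: C8a of ring A of unit 2 is ortho to the C4 carbonyl and meta to both ring oxygens O5 and O7, so as C–F it is a carbonyl-activated SNAr site that the two alkoxy donors do not deactivate. Because the fluorine carbon of 6 becomes C8a, the neighbouring carbon carrying unit 1 can only be C8 (no 6/8 ambiguity).
4. Stereochemistry: C2 of unit 2 (S) comes from Ru–BINAP hydrogenation of keto ester 14 and is kept through ring closure because its C–O bond is never broken. C2 of unit 1 (R) is selected by a transfer-hydrogenative kinetic resolution of rac-11. C3 of unit 1 (S) is the thermodynamic trans position.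

Key step: step 12

Remark: flavanone numbering is used within each unit; unit 1 is the 3-linked eriodictyol-type half, unit 2 the 8-linked naringenin-type half.
Remark: keto ester 14 is taken as commercially available.
Remark: the flavan-4-ols 12 to 22 are drawn as the all-equatorial (2,3-trans, 3,4-trans) isomers; the C4 configuration is erased in step 14 and C3 can re-equilibrate to trans there.

**Step 1**
Reactants: 1 5-fluorobenzene-1,3-diol
Product: 2 1,3-bis(benzyloxy)-5-fluorobenzene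
Conditions: BnBr, K2CO3, DMF, 60 °C
Reagents that add atoms: benzyl bromide, BrCc1ccccc1
Why: Williamson etherification of both phenols; the aryl fluoride is inert to carbonate.

**Step 2**
Reactants: 2 1,3-bis(benzyloxy)-5-fluorobenzene
Product: 3 1,5-bis(benzyloxy)-2-bromo-3-fluorobenzene
Conditions: NBS (1 equiv), MeCN, 0 °C
Reagents that add atoms: N-bromosuccinimide, O=C1CCC(=O)N1Br
Why: Electrophilic aromatic bromination should go para to one benzyloxy group and ortho to fluorine rather than into the more hindered position between the two benzyloxy groups, as with 5-substituted resorcinol diethers.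

**Step 3**
Reactants: 3 1,5-bis(benzyloxy)-2-bromo-3-fluorobenzene
Product: 5 1-[2,4-bis(benzyloxy)-6-fluorophenyl]ethan-1-one, via aryllithium 4 (not isolated)
Conditions: n-BuLi, THF, −78 °C; then N-methoxy-N-methylacetamide, −78 to −50 °C; aq. NH4Cl
Reagents that add atoms: N-methoxy-N-methylacetamide, CC(=O)N(C)OC
Why: Bromine–lithium exchange followed by Weinreb ketone synthesis; the chelated tetrahedral adduct stops at the ketone, and the ortho-fluoro aryllithium is kept cold so that it does not lose LiF to an aryne.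

**Step 4**
Reactants: 2 1,3-bis(benzyloxy)-5-fluorobenzene
Product: 6 1,5-bis(benzyloxy)-2,4-dibromo-3-fluorobenzene
Conditions: NBS (2.1 equiv), MeCN, 0 to 20 °C
Reagents that add atoms: N-bromosuccinimide, O=C1CCC(=O)N1Br
Why: Twofold electrophilic bromination at the two equivalent positions ortho to fluorine gives a mirror-symmetric dibromide and leaves the carbon between the benzyloxy groups (later C6 of unit 2) as C–H.

**Step 5**
Reactants: 5 1-[2,4-bis(benzyloxy)-6-fluorophenyl]ethan-1-one; 6 1,5-bis(benzyloxy)-2,4-dibromo-3-fluorobenzene (threefold excess)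
Product: 7 1-[2,4-bis(benzyloxy)-6-fluorophenyl]-2-[4,6-bis(benzyloxy)-3-bromo-2-fluorophenyl]ethan-1-one
Conditions: Pd2(dba)3, XPhos, K3PO4, toluene, 90 °C
Reagents that add atoms: none
Why: Buchwald–Hartwig-type palladium-catalysed α-arylation of a methyl ketone makes the future C3(unit 1)–C8(unit 2) bond; the excess of symmetric 6 favours mono-coupling, the doubly ortho-substituted aryl group blocks a second arylation, and the weak base spares the activated C–F bond.

**Step 6**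
Reactants: 7 1-[2,4-bis(benzyloxy)-6-fluorophenyl]-2-[4,6-bis(benzyloxy)-3-bromo-2-fluorophenyl]ethan-1-one; 8 3,4-bis(benzyloxy)benzaldehyde
Product: 11 rac-(2R,3S)-5,7-bis(benzyloxy)-2-[3,4-bis(benzyloxy)phenyl]-3-[4,6-bis(benzyloxy)-3-bromo-2-fluorophenyl]chroman-4-one, via potassium enolate 9 (not isolated), via potassium aldolate 10 (not isolated)
Conditions: KN(SiMe3)2 (1.0 equiv), THF, −78 °C; then 8, −78 to 20 °C; then DBU (cat.), 20 °C
Reagents that add atoms: none
Why: Aldol addition followed by intramolecular SNAr: the reversible aldolate is drained by irreversible fluoride displacement at the carbonyl-activated ring A carbon (the other fluorine has no activating carbonyl), and DBU should equilibrate C2/C3 to the trans isomer with both aryl groups equatorial; the product is racemic at this stage.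

**Step 7**
Reactants: 11 rac-(2R,3S)-5,7-bis(benzyloxy)-2-[3,4-bis(benzyloxy)phenyl]-3-[4,6-bis(benzyloxy)-3-bromo-2-fluorophenyl]chroman-4-one
Product: 12 (2R,3R,4R)-5,7-bis(benzyloxy)-2-[3,4-bis(benzyloxy)phenyl]-3-[4,6-bis(benzyloxy)-3-bromo-2-fluorophenyl]chroman-4-ol
Conditions: RuCl(p-cymene)[(R,R)-TsDPEN] (cat.), HCO2H/Et3N (5:2), EtOAc, 30 °C, stopped near half conversion
Reagents that add atoms: none
Why: Noyori–Ikariya asymmetric transfer hydrogenation run as a kinetic resolution, a known way to resolve racemic flavanones: the (R,R) catalyst forms the (4R) carbinol and only in the (2R,3S) enantiomer does this coincide with the favoured axial hydride delivery to the all-equatorial alcohol, so C2 of unit 1 is selected as (R), the (2S,3R) ketone is left behind (it can be racemised with DBU through its chalcone and recycled), and the reduction also masks the enolisable ketone ahead of steps 11 and 12.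

**Step 8**
Reactants: 12 (2R,3R,4R)-5,7-bis(benzyloxy)-2-[3,4-bis(benzyloxy)phenyl]-3-[4,6-bis(benzyloxy)-3-bromo-2-fluorophenyl]chroman-4-ol
Product: 13 (2R,3S,4R)-5,7-bis(benzyloxy)-2-[3,4-bis(benzyloxy)phenyl]-3-[4,6-bis(benzyloxy)-3-bromo-2-fluorophenyl]-4-(triethylsilyloxy)chromane
Conditions: Et3SiOTf, 2,6-lutidine, CH2Cl2, −78 °C
Reagents that add atoms: triethylsilyl trifluoromethanesulfonate, CC[Si](CC)(CC)OS(=O)(=O)C(F)(F)F
Why: Silylation of the hindered benzylic alcohol under buffered conditions; the ether survives n-BuLi and keeps the C4 oxygen from closing a five-membered ring onto the C–F carbon in step 12.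

**Step 9**
Reactants: 14 ethyl 3-[4-(benzyloxy)phenyl]-3-oxopropanoate
Product: 15 ethyl (3S)-3-[4-(benzyloxy)phenyl]-3-hydroxypropanoate
Conditions: RuCl2[(R)-BINAP] (cat.), H2 (50 atm), EtOH, 60 °C
Reagents that add atoms: none
Why: Noyori asymmetric hydrogenation of a β-keto ester; the (R)-BINAP catalyst should deliver hydrogen to the chelated keto ester to give the (S) carbinol of β-aryl substrates, and the benzyl ether is inert to the ruthenium catalyst.

**Step 10**
Reactants: 15 ethyl (3S)-3-[4-(benzyloxy)phenyl]-3-hydroxypropanoate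
Product: 16 (3S)-3-[4-(benzyloxy)phenyl]-3-hydroxy-N-methoxy-N-methylpropanamide
Conditions: MeNH(OMe)·HCl, i-PrMgCl, THF, −20 to 0 °C
Reagents that add atoms: N,O-dimethylhydroxylamine hydrochloride, CNOC.Cl
Why: Weinreb amidation of an ester with the magnesium amide; it tolerates the free β-hydroxyl (held as its magnesium alkoxide) and does not touch the carbinol stereocentre.

**Step 11**
Reactants: 13 (2R,3S,4R)-5,7-bis(benzyloxy)-2-[3,4-bis(benzyloxy)phenyl]-3-[4,6-bis(benzyloxy)-3-bromo-2-fluorophenyl]-4-(triethylsilyloxy)chromane; 16 (3S)-3-[4-(benzyloxy)phenyl]-3-hydroxy-N-methoxy-N-methylpropanamide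
Product: 19 (3S)-1-{4,6-bis(benzyloxy)-2-fluoro-3-[(2R,3S,4R)-5,7-bis(benzyloxy)-2-[3,4-bis(benzyloxy)phenyl]-4-(triethylsilyloxy)chroman-3-yl]phenyl}-3-[4-(benzyloxy)phenyl]-3-hydroxypropan-1-one, via aryllithium 17 (not isolated), via chloromagnesium alkoxide 18 (not isolated)
Conditions: 13: n-BuLi, THF, −78 °C; 16: i-PrMgCl (1 equiv), THF, −40 °C; solutions combined at −78 °C, then to −50 °C; aq. NH4Cl
Reagents that add atoms: none
Why: Bromine–lithium exchange and Weinreb ketone synthesis join the two halves at C4–C4a of unit 2; the hydroxyl of 16 is pre-masked as its alkoxide so it does not quench the aryllithium, and the low temperature suppresses LiF loss from the ortho-fluoro aryllithium.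

**Step 12**
Reactants: 19 (3S)-1-{4,6-bis(benzyloxy)-2-fluoro-3-[(2R,3S,4R)-5,7-bis(benzyloxy)-2-[3,4-bis(benzyloxy)phenyl]-4-(triethylsilyloxy)chroman-3-yl]phenyl}-3-[4-(benzyloxy)phenyl]-3-hydroxypropan-1-one
Product: 21 (2S)-5,7-bis(benzyloxy)-2-[4-(benzyloxy)phenyl]-8-[(2R,3S,4R)-5,7-bis(benzyloxy)-2-[3,4-bis(benzyloxy)phenyl]-4-(triethylsilyloxy)chroman-3-yl]chroman-4-one, via potassium alkoxide 20 (not isolated)
Conditions: KN(SiMe3)2 (1.05 equiv), 18-crown-6, THF, −78 to −20 °C; then AcOH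
Reagents that add atoms: none
Why: KN(SiMe3)2 turns the free carbinol into the potassium alkoxide 20, whose oxygen adds to the fluorine-bearing carbon (the future C8a of unit 2) to give a Meisenheimer adduct with the charge on the ortho C4 carbonyl, and loss of fluoride restores the arene. The closest known reaction type is the intramolecular SNAr etherification of 3-hydroxy-1-(2-fluoroaryl)propan-1-ones to chroman-4-ones and flavanones. The one ring formed (O1, C2, C3, C4, C4a, C8a of unit 2) closes in the 6-endo-trig addition–elimination mode, the alkoxide attacking the β-carbon of the aryl ketone seen as a vinylogous acyl fluoride. No new stereocentre is made: C2 of unit 2 keeps the (S) configuration set in step 9 because the bond formed is O–aryl and the benzylic C–O bond is never broken, which a closure at C2 (oxa-Michael or Mitsunobu on this p-alkoxybenzylic carbinol) could not guarantee. The step needs ring closure to outrun retro-aldol cleavage and dehydration of the aldolate, which the crown-ether-activated alkoxide at low temperature and fluorine as nucleofuge on a carbon ortho to the carbonyl and only meta to the two benzyloxy donors should secure. It also needs attack at C–F rather than at the other ortho carbon (C–OBn) and no interference from unit 1, which the better nucleofuge and the non-enolisable, O-silylated flavan form of unit 1 should secure.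

**Step 13**
Reactants: 21 (2S)-5,7-bis(benzyloxy)-2-[4-(benzyloxy)phenyl]-8-[(2R,3S,4R)-5,7-bis(benzyloxy)-2-[3,4-bis(benzyloxy)phenyl]-4-(triethylsilyloxy)chroman-3-yl]chroman-4-one
Product: 22 (2S)-5,7-bis(benzyloxy)-2-[4-(benzyloxy)phenyl]-8-[(2R,3R,4R)-5,7-bis(benzyloxy)-2-[3,4-bis(benzyloxy)phenyl]-4-hydroxychroman-3-yl]chroman-4-one
Conditions: Bu4NF, AcOH (1:1), THF, 0 to 20 °C
Reagents that add atoms: none
Why: Fluoride desilylation buffered with acetic acid, so that the now base-sensitive flavanone of unit 2 does not ring-open (retro-oxa-Michael) and no strong acid ionises the electron-rich C4 carbinol.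

**Step 14**
Reactants: 22 (2S)-5,7-bis(benzyloxy)-2-[4-(benzyloxy)phenyl]-8-[(2R,3R,4R)-5,7-bis(benzyloxy)-2-[3,4-bis(benzyloxy)phenyl]-4-hydroxychroman-3-yl]chroman-4-one
Product: 23 (2S)-5,7-bis(benzyloxy)-2-[4-(benzyloxy)phenyl]-8-[(2R,3S)-5,7-bis(benzyloxy)-2-[3,4-bis(benzyloxy)phenyl]-4-oxochroman-3-yl]chroman-4-one
Conditions: Dess–Martin periodinane, pyridine, CH2Cl2, 0 to 20 °C
Reagents that add atoms: none
Why: Dess–Martin oxidation of the benzylic alcohol restores the C4 ketone of unit 1 under near-neutral conditions; C3 of unit 1 is already in the thermodynamic trans position, and any cis material would equilibrate to it by enolisation.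

**Step 15**
Reactants: 23 (2S)-5,7-bis(benzyloxy)-2-[4-(benzyloxy)phenyl]-8-[(2R,3S)-5,7-bis(benzyloxy)-2-[3,4-bis(benzyloxy)phenyl]-4-oxochroman-3-yl]chroman-4-one
Product: 24 (2S)-8-[(2R,3S)-2-(3,4-dihydroxyphenyl)-5,7-dihydroxy-4-oxochroman-3-yl]-5,7-dihydroxy-2-(4-hydroxyphenyl)chroman-4-one
Conditions: H2 (1 atm), Pd/C, EtOAc/MeOH, 20 °C
Reagents that add atoms: none
Why: Hydrogenolysis of the seven benzyl ethers under neutral conditions, without acid or base, so neither flavanone should epimerise or ring-open; the aryl ketones and the ring C2–O bonds should survive a short exposure at atmospheric pressure.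

**Compound list**
1 | 5-fluorobenzene-1,3-diol | Oc1cc(O)cc(F)c1 | starting material
2 | 1,3-bis(benzyloxy)-5-fluorobenzene | Fc1cc(OCc2ccccc2)cc(OCc2ccccc2)c1 | intermediate
3 | 1,5-bis(benzyloxy)-2-bromo-3-fluorobenzene | Fc1cc(OCc2ccccc2)cc(OCc2ccccc2)c1Br | intermediate
4 | [2,4-bis(benzyloxy)-6-fluorophenyl]lithium | [Li]c1c(F)cc(OCc2ccccc2)cc1OCc1ccccc1 | intermediate (not isolated)
5 | 1-[2,4-bis(benzyloxy)-6-fluorophenyl]ethan-1-one | CC(=O)c1c(F)cc(OCc2ccccc2)cc1OCc1ccccc1 | intermediate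
6 | 1,5-bis(benzyloxy)-2,4-dibromo-3-fluorobenzene | Fc1c(Br)c(OCc2ccccc2)cc(OCc2ccccc2)c1Br | intermediate
7 | 1-[2,4-bis(benzyloxy)-6-fluorophenyl]-2-[4,6-bis(benzyloxy)-3-bromo-2-fluorophenyl]ethan-1-one | O=C(Cc1c(F)c(Br)c(OCc2ccccc2)cc1OCc1ccccc1)c1c(F)cc(OCc2ccccc2)cc1OCc1ccccc1 | intermediate
8 | 3,4-bis(benzyloxy)benzaldehyde | O=Cc1ccc(OCc2ccccc2)c(OCc2ccccc2)c1 | starting material
9 | potassium (Z)-enolate of 7 | [K+].[O-]/C(=C\c1c(F)c(Br)c(OCc2ccccc2)cc1OCc1ccccc1)c1c(F)cc(OCc2ccccc2)cc1OCc1ccccc1 | intermediate (not isolated)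
10 | potassium aldolate of 7 and 8 (mixture of stereoisomers) | [K+].[O-]C(c1ccc(OCc2ccccc2)c(OCc2ccccc2)c1)C(C(=O)c1c(F)cc(OCc2ccccc2)cc1OCc1ccccc1)c1c(F)c(Br)c(OCc2ccccc2)cc1OCc1ccccc1 | intermediate (not isolated)
11 | rac-(2R,3S)-5,7-bis(benzyloxy)-2-[3,4-bis(benzyloxy)phenyl]-3-[4,6-bis(benzyloxy)-3-bromo-2-fluorophenyl]chroman-4-one (trans racemate; one enantiomer drawn) | Brc1c(F)c([C@@H]2C(=O)c3c(OCc4ccccc4)cc(OCc4ccccc4)cc3O[C@H]2c2ccc(OCc3ccccc3)c(OCc3ccccc3)c2)c(OCc2ccccc2)cc1OCc1ccccc1 | intermediate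
12 | (2R,3R,4R)-5,7-bis(benzyloxy)-2-[3,4-bis(benzyloxy)phenyl]-3-[4,6-bis(benzyloxy)-3-bromo-2-fluorophenyl]chroman-4-ol (2,3-trans, 3,4-trans) | Brc1c(F)c([C@@H]2[C@@H](O)c3c(OCc4ccccc4)cc(OCc4ccccc4)cc3O[C@H]2c2ccc(OCc3ccccc3)c(OCc3ccccc3)c2)c(OCc2ccccc2)cc1OCc1ccccc1 | intermediate
13 | (2R,3S,4R)-5,7-bis(benzyloxy)-2-[3,4-bis(benzyloxy)phenyl]-3-[4,6-bis(benzyloxy)-3-bromo-2-fluorophenyl]-4-(triethylsilyloxy)chromane | Brc1c(F)c([C@@H]2[C@@H](O[Si](CC)(CC)CC)c3c(OCc4ccccc4)cc(OCc4ccccc4)cc3O[C@H]2c2ccc(OCc3ccccc3)c(OCc3ccccc3)c2)c(OCc2ccccc2)cc1OCc1ccccc1 | intermediate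
14 | ethyl 3-[4-(benzyloxy)phenyl]-3-oxopropanoate | CCOC(=O)CC(=O)c1ccc(OCc2ccccc2)cc1 | starting material
15 | ethyl (3S)-3-[4-(benzyloxy)phenyl]-3-hydroxypropanoate | CCOC(=O)C[C@@H](c1ccc(OCc2ccccc2)cc1)O | intermediate
16 | (3S)-3-[4-(benzyloxy)phenyl]-3-hydroxy-N-methoxy-N-methylpropanamide | CON(C)C(=O)C[C@@H](c1ccc(OCc2ccccc2)cc1)O | intermediate
17 | aryllithium from 13 (Li in place of Br) | [Li]c1c(F)c([C@@H]2[C@@H](O[Si](CC)(CC)CC)c3c(OCc4ccccc4)cc(OCc4ccccc4)cc3O[C@H]2c2ccc(OCc3ccccc3)c(OCc3ccccc3)c2)c(OCc2ccccc2)cc1OCc1ccccc1 | intermediate (not isolated)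
18 | chloromagnesium alkoxide of 16 | CON(C)C(=O)C[C@@H](c1ccc(OCc2ccccc2)cc1)O[Mg]Cl | intermediate (not isolated)
19 | (3S)-1-{4,6-bis(benzyloxy)-2-fluoro-3-[(2R,3S,4R)-5,7-bis(benzyloxy)-2-[3,4-bis(benzyloxy)phenyl]-4-(triethylsilyloxy)chroman-3-yl]phenyl}-3-[4-(benzyloxy)phenyl]-3-hydroxypropan-1-one | O=C(C[C@@H](c1ccc(OCc2ccccc2)cc1)O)c1c(F)c([C@@H]2[C@@H](O[Si](CC)(CC)CC)c3c(OCc4ccccc4)cc(OCc4ccccc4)cc3O[C@H]2c2ccc(OCc3ccccc3)c(OCc3ccccc3)c2)c(OCc2ccccc2)cc1OCc1ccccc1 | intermediate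
20 | potassium alkoxide of 19 | [K+].O=C(C[C@@H](c1ccc(OCc2ccccc2)cc1)[O-])c1c(F)c([C@@H]2[C@@H](O[Si](CC)(CC)CC)c3c(OCc4ccccc4)cc(OCc4ccccc4)cc3O[C@H]2c2ccc(OCc3ccccc3)c(OCc3ccccc3)c2)c(OCc2ccccc2)cc1OCc1ccccc1 | intermediate (not isolated)
21 | (2S)-5,7-bis(benzyloxy)-2-[4-(benzyloxy)phenyl]-8-[(2R,3S,4R)-5,7-bis(benzyloxy)-2-[3,4-bis(benzyloxy)phenyl]-4-(triethylsilyloxy)chroman-3-yl]chroman-4-one | O=C1C[C@@H](c2ccc(OCc3ccccc3)cc2)Oc2c1c(OCc1ccccc1)cc(OCc1ccccc1)c2[C@@H]1[C@@H](O[Si](CC)(CC)CC)c2c(OCc3ccccc3)cc(OCc3ccccc3)cc2O[C@H]1c1ccc(OCc2ccccc2)c(OCc2ccccc2)c1 | intermediate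
22 | (2S)-5,7-bis(benzyloxy)-2-[4-(benzyloxy)phenyl]-8-[(2R,3R,4R)-5,7-bis(benzyloxy)-2-[3,4-bis(benzyloxy)phenyl]-4-hydroxychroman-3-yl]chroman-4-one | O=C1C[C@@H](c2ccc(OCc3ccccc3)cc2)Oc2c1c(OCc1ccccc1)cc(OCc1ccccc1)c2[C@@H]1[C@@H](O)c2c(OCc3ccccc3)cc(OCc3ccccc3)cc2O[C@H]1c1ccc(OCc2ccccc2)c(OCc2ccccc2)c1 | intermediate
23 | (2S)-5,7-bis(benzyloxy)-2-[4-(benzyloxy)phenyl]-8-[(2R,3S)-5,7-bis(benzyloxy)-2-[3,4-bis(benzyloxy)phenyl]-4-oxochroman-3-yl]chroman-4-one | O=C1C[C@@H](c2ccc(OCc3ccccc3)cc2)Oc2c1c(OCc1ccccc1)cc(OCc1ccccc1)c2[C@@H]1C(=O)c2c(OCc3ccccc3)cc(OCc3ccccc3)cc2O[C@H]1c1ccc(OCc2ccccc2)c(OCc2ccccc2)c1 | intermediate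
24 | (2S)-8-[(2R,3S)-2-(3,4-dihydroxyphenyl)-5,7-dihydroxy-4-oxochroman-3-yl]-5,7-dihydroxy-2-(4-hydroxyphenyl)chroman-4-one | O=C1C[C@@H](c2ccc(O)cc2)Oc2c1c(O)cc(O)c2[C@@H]1C(=O)c2c(O)cc(O)cc2O[C@H]1c1ccc(O)c(O)c1 | target

**Step count and risks**
Total steps: 15. Longest linear sequence: 12 steps (1, 2, 3, 5, 6, 7, 8, 11, 12, 13, 14, 15).

Most likely to fail:

Step 12. The potassium aldolate may undergo retro-aldol cleavage and re-addition (loss of configurational purity at C2 of unit 2) or dehydration before it closes the ring. Fallback, from 19 back to 23: the ketone of 19 is first reduced (NaBH4, MeOH/THF, 0 °C) to the 1,3-diol F1, in which neither retro-aldol nor E1cB is possible. The C2 alkoxide is then closed onto the now non-activated fluoroarene at higher temperature (KN(SiMe3)2, DMF, 60–80 °C, the known SNAr of tethered alkoxides on unactivated aryl fluorides; the benzylic C4 oxygen cannot reach the ring) to give the flavan-4-ol F2. Desilylation as in step 13 gives the diol F3, and an excess of Dess–Martin periodinane oxidises both benzylic alcohols to 23.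

Step 7. Hydride transfer to the crowded C4 carbonyl may be too slow, or the discrimination between the enantiomers too small. Fallback, from 11 back to 12: NaBH4 reduction (axial hydride delivery) gives the racemic all-trans alcohol F4. Esterification with (S)-2-methoxy-2-phenylacetic acid (DCC, DMAP) gives the diastereomeric esters, the ester of 12 F5 and the ester of its enantiomer F6, which are separated by chromatography or crystallisation. Hydrolysis of F5 (LiOH, THF/MeOH/H2O) returns 12.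

Step 6. The aldol equilibrium of the doubly ortho-substituted enolate may be unfavourable, and dehydration to a chalcone that cannot cyclise may outrun ring closure. Fallback, from 7 and 8 back to 11: Knoevenagel condensation (piperidine, AcOH, toluene, reflux with water removal) is run on purpose to give the α-aryl chalcone F7, which has no acidic α-hydrogen, so its carbonyl still activates the ring A fluorine. KOH in DMSO replaces that fluorine by hydroxide to give the 2'-hydroxychalcone F8, which closes by oxa-Michael addition (DBU) to rac-11, the classical chalcone-to-flavanone route.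

**Further compounds**
F1 | step 12 | (3S)-1-{4,6-bis(benzyloxy)-2-fluoro-3-[(2R,3S,4R)-5,7-bis(benzyloxy)-2-[3,4-bis(benzyloxy)phenyl]-4-(triethylsilyloxy)chroman-3-yl]phenyl}-3-[4-(benzyloxy)phenyl]propane-1,3-diol (C1 epimers) | OC(C[C@@H](c1ccc(OCc2ccccc2)cc1)O)c1c(F)c([C@@H]2[C@@H](O[Si](CC)(CC)CC)c3c(OCc4ccccc4)cc(OCc4ccccc4)cc3O[C@H]2c2ccc(OCc3ccccc3)c(OCc3ccccc3)c2)c(OCc2ccccc2)cc1OCc1ccccc1
F2 | step 12 | (2S)-5,7-bis(benzyloxy)-2-[4-(benzyloxy)phenyl]-8-[(2R,3S,4R)-5,7-bis(benzyloxy)-2-[3,4-bis(benzyloxy)phenyl]-4-(triethylsilyloxy)chroman-3-yl]chroman-4-ol (C4 epimers) | OC1C[C@@H](c2ccc(OCc3ccccc3)cc2)Oc2c1c(OCc1ccccc1)cc(OCc1ccccc1)c2[C@@H]1[C@@H](O[Si](CC)(CC)CC)c2c(OCc3ccccc3)cc(OCc3ccccc3)cc2O[C@H]1c1ccc(OCc2ccccc2)c(OCc2ccccc2)c1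
F3 | step 12 | (2S)-5,7-bis(benzyloxy)-2-[4-(benzyloxy)phenyl]-8-[(2R,3R,4R)-5,7-bis(benzyloxy)-2-[3,4-bis(benzyloxy)phenyl]-4-hydroxychroman-3-yl]chroman-4-ol (C4 epimers of unit 2) | OC1C[C@@H](c2ccc(OCc3ccccc3)cc2)Oc2c1c(OCc1ccccc1)cc(OCc1ccccc1)c2[C@@H]1[C@@H](O)c2c(OCc3ccccc3)cc(OCc3ccccc3)cc2O[C@H]1c1ccc(OCc2ccccc2)c(OCc2ccccc2)c1
F4 | step 7 | racemic all-trans chroman-4-ol (12 together with its enantiomer) | Brc1c(F)c([C@@H]2[C@@H](O)c3c(OCc4ccccc4)cc(OCc4ccccc4)cc3O[C@H]2c2ccc(OCc3ccccc3)c(OCc3ccccc3)c2)c(OCc2ccccc2)cc1OCc1ccccc1.Brc1c(F)c([C@H]2[C@H](O)c3c(OCc4ccccc4)cc(OCc4ccccc4)cc3O[C@@H]2c2ccc(OCc3ccccc3)c(OCc3ccccc3)c2)c(OCc2ccccc2)cc1OCc1ccccc1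
F5 | step 7 | (S)-2-methoxy-2-phenylacetate ester of 12 | Brc1c(F)c([C@@H]2[C@@H](OC(=O)[C@@H](OC)c3ccccc3)c3c(OCc4ccccc4)cc(OCc4ccccc4)cc3O[C@H]2c2ccc(OCc3ccccc3)c(OCc3ccccc3)c2)c(OCc2ccccc2)cc1OCc1ccccc1
F6 | step 7 | (S)-2-methoxy-2-phenylacetate ester of the enantiomer of 12 | Brc1c(F)c([C@H]2[C@H](OC(=O)[C@@H](OC)c3ccccc3)c3c(OCc4ccccc4)cc(OCc4ccccc4)cc3O[C@@H]2c2ccc(OCc3ccccc3)c(OCc3ccccc3)c2)c(OCc2ccccc2)cc1OCc1ccccc1
F7 | step 6 | 1-[2,4-bis(benzyloxy)-6-fluorophenyl]-2-[4,6-bis(benzyloxy)-3-bromo-2-fluorophenyl]-3-[3,4-bis(benzyloxy)phenyl]prop-2-en-1-one | O=C(C(=Cc1ccc(OCc2ccccc2)c(OCc2ccccc2)c1)c1c(F)c(Br)c(OCc2ccccc2)cc1OCc1ccccc1)c1c(F)cc(OCc2ccccc2)cc1OCc1ccccc1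
F8 | step 6 | 1-[2,4-bis(benzyloxy)-6-hydroxyphenyl]-2-[4,6-bis(benzyloxy)-3-bromo-2-fluorophenyl]-3-[3,4-bis(benzyloxy)phenyl]prop-2-en-1-one | O=C(C(=Cc1ccc(OCc2ccccc2)c(OCc2ccccc2)c1)c1c(F)c(Br)c(OCc2ccccc2)cc1OCc1ccccc1)c1c(O)cc(OCc2ccccc2)cc1OCc1ccccc1
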